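The route rests on cutting ring B at O1–C2 and, in the same stroke, both aryl bonds of its vicinal stereocentres: C2–C1′ (ring C) and C3–C3a (ring A). This C2/C3 pair, one aryl each and oxygen on C2, is what an anti diarylation of a boron-bearing alkene leaves behind. One palladium-catalysed conjunctive coupling therefore joins three pieces: lithiated ring C adds to boron of an E 3-silyloxypropenyl boronic ester, the ring-A iodide is then delivered to C3 while ring C shifts to C2, setting C3 absolutely and leaving boron on C2 as the future O1 site. Precursors: a doubly protected 5-iodovanillin, a MOM-protected bromosyringol and a hindered alkenyl boronate.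

Key step: step 6

Assumptions: benzofuran numbering is used (ring A = benzo ring, ring B = dihydrofuran, ring C = the 4-hydroxy-3,5-dimethoxyphenyl group). Which antipode of the MandyPhos ligand leads to the (1S,2R) coupling product is to be settled in a pilot run; both antipodes are sold, and the route is written for the one that does.

Step 1
Reactants: 1 5-iodovanillin (4-hydroxy-3-iodo-5-methoxybenzaldehyde)
Product: 2 3-iodo-5-methoxy-4-(methoxymethoxy)benzaldehyde
Conditions: MOMCl, i-Pr2NEt, CH2Cl2, 0 °C → rt
Reagents that add atoms: chloromethyl methyl ether, COCCl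
Why: Williamson-type O-alkylation of the acidic, para-formyl-activated phenol by the reactive α-chloro ether (MOM protection) should be clean, the aldehyde being inert to the amine base.

Step 2
Reactants: 2 3-iodo-5-methoxy-4-(methoxymethoxy)benzaldehyde
Product: 3 2-[3-iodo-5-methoxy-4-(methoxymethoxy)phenyl]-1,3-dioxolane
Conditions: (Me3SiOCH2)2, Me3SiOTf (cat.), CH2Cl2, −78 → −20 °C; pyridine quench
Reagents that add atoms: 1,2-bis(trimethylsilyloxy)ethane, C[Si](C)(C)OCCO[Si](C)(C)C
Why: Noyori acetalisation, in which the silyl-activated carbonyl is captured by the bis-silyl ether and irreversible loss of hexamethyldisiloxane drives the reaction, is aprotic and cold and should therefore spare the aryl MOM ether that a hot protic acid/diol acetalisation would endanger.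

Step 3
Reactants: 4 4-bromo-2,6-dimethoxyphenol
Product: 5 5-bromo-1,3-dimethoxy-2-(methoxymethoxy)benzene
Conditions: NaH, MOMCl, THF/DMF, 0 °C → rt
Reagents that add atoms: chloromethyl methyl ether, COCCl
Why: the sodium phenoxide of the doubly ortho-substituted phenol is alkylated by MOMCl (Williamson ether synthesis), giving an ether that tolerates t-BuLi and falls in the final acid step.

Step 4
Reactants: 6 acenaphthylene-1,2-dione (acenaphthoquinone)
Product: 7 cis-1,2-dimethyl-1,2-dihydroacenaphthylene-1,2-diol (meso)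
Conditions: AlMe3 (3 equiv), toluene, 0 °C → rt; aq. HCl work-up; recrystallisation
Reagents that add atoms: trimethylaluminium, C[Al](C)C
Why: double 1,2-addition of methyl to the 1,2-dione, the second methyl entering anti to the bulky aluminium alkoxide on the neighbouring carbon, should give the cis (meso, achiral) diol, which crystallisation frees from any trans isomer.

Step 5
Reactants: 8 tert-butyldimethyl(prop-2-yn-1-yloxy)silane, 7 cis-1,2-dimethyl-1,2-dihydroacenaphthylene-1,2-diol
Product: 10 (E)-3-(tert-butyldimethylsilyloxy)prop-1-en-1-ylboronic acid cis-1,2-dimethylacenaphthylene-1,2-diyl ester, via catechol alkenylboronate 9 (not isolated)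
Conditions: catecholborane, THF, 65 °C; then 7, rt → 40 °C; aq. NaHCO3 wash
Reagents that add atoms: catecholborane, B1Oc2ccccc2O1
Why: syn hydroboration of the terminal alkyne puts boron on the terminal carbon and fixes the E geometry, and the labile catechol ester then transesterifies with the chelating ditertiary diol; this hindered ester is chosen over a pinacol ester because β-substituted alkenyl pinacol boronates tend to undergo direct Suzuki coupling under the conditions of the next step.

Step 6
Reactants: 5 5-bromo-1,3-dimethoxy-2-(methoxymethoxy)benzene, 10 (E)-3-(tert-butyldimethylsilyloxy)prop-1-en-1-ylboronic acid cis-1,2-dimethylacenaphthylene-1,2-diyl ester, 3 2-[3-iodo-5-methoxy-4-(methoxymethoxy)phenyl]-1,3-dioxolane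
Product: 13 (1S,2R)-3-(tert-butyldimethylsilyloxy)-1-[3,5-dimethoxy-4-(methoxymethoxy)phenyl]-2-[5-(1,3-dioxolan-2-yl)-3-methoxy-2-(methoxymethoxy)phenyl]propylboronic acid cis-1,2-dimethylacenaphthylene-1,2-diyl ester, via aryllithium 11 (not isolated), via lithium boronate complex 12 (not isolated)
Conditions: 5, t-BuLi (2 equiv), THF, −78 °C; then 10, −78 °C → rt; then 3 (limiting), Pd(OAc)2 (3 mol%), MandyPhos ligand 1,1′-bis[bis(4-methoxy-3,5-dimethylphenyl)phosphino]-2,2′-bis[α-(dimethylamino)benzyl]ferrocene (C64H74FeN2O4P2, 3.6 mol%), NaOTf (3 equiv), THF, 60 °C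
Reagents that add atoms: none
Why: Oxidative addition of 3 to zerovalent palladium and removal of iodide by NaOTf should give a cationic aryl palladium species (divalent palladium) that binds the alkene of the four-coordinate boronate 12; this activation triggers a 1,2-shift of ring C from boron to C2 anti to palladium at C3, and reductive elimination with retention then joins C3 to ring A. The closest known reaction type is the enantioselective palladium-catalysed conjunctive cross-coupling of aryllithium-derived boronates of β-substituted alkenyl boronic esters with aryl electrophiles. No ring is closed. The C3 centre is set by the chiral bisphosphine, which chooses the alkene face that palladium binds, and the C2 centre follows from the stereospecific anti addition across the E double bond, so a single (1S,2R) diastereomer is expected. The step needs the metallate shift to outrun direct transmetalation of the alkenyl group (Suzuki coupling) and β-hydride or β-silyloxy elimination from the alkyl palladium intermediate; the bulky acenaphthene-derived diol on boron, the halide-free cationic palladium centre and the wide-bite-angle ligand are there to secure this. Chemoselectivity is built in because the ring-C bromide is consumed in making 11 before the catalyst is added, so only iodide 3 meets palladium.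

Step 7
Reactants: 13 (1S,2R)-3-(tert-butyldimethylsilyloxy)-1-[3,5-dimethoxy-4-(methoxymethoxy)phenyl]-2-[5-(1,3-dioxolan-2-yl)-3-methoxy-2-(methoxymethoxy)phenyl]propylboronic acid cis-1,2-dimethylacenaphthylene-1,2-diyl ester
Product: 14 (1S,2R)-3-(tert-butyldimethylsilyloxy)-1-[3,5-dimethoxy-4-(methoxymethoxy)phenyl]-2-[5-(1,3-dioxolan-2-yl)-3-methoxy-2-(methoxymethoxy)phenyl]propan-1-ol
Conditions: 30% H2O2, 3 M NaOH, THF, 0 °C → rt
Reagents that add atoms: hydrogen peroxide, OO
Why: in this boronate oxidation hydroperoxide adds to boron and the benzylic carbon migrates from boron to oxygen with retention, so C2 keeps its configuration, while the MOM ethers, silyl ether and dioxolane are base-stable and the dioxolane keeps the aldehyde out of a Dakin oxidation.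

Step 8
Reactants: 14 (1S,2R)-3-(tert-butyldimethylsilyloxy)-1-[3,5-dimethoxy-4-(methoxymethoxy)phenyl]-2-[5-(1,3-dioxolan-2-yl)-3-methoxy-2-(methoxymethoxy)phenyl]propan-1-ol
Product: 16 (2S,3R)-2-(4-hydroxy-3,5-dimethoxyphenyl)-3-(hydroxymethyl)-7-methoxy-2,3-dihydro-1-benzofuran-5-carbaldehyde, via unmasked triol aldehyde 15 (not isolated)
Conditions: aq. HCl, MeOH, 0 °C → rt (no heating); then H2O
Reagents that add atoms: water, O
Why: acid removes both MOM ethers (methanol taking up the formaldehyde unit), the silyl ether and the dioxolane, and the para-hydroxybenzylic alcohol of 15 then ionises to a quinone-methide-type cation that the ring-A phenol captures in a 5-exo-trig cycloetherification forming O1–C2, the reversible closure settling on the trans ring with ring C opposite the C3 hydroxymethyl group while C3 itself is untouched.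

Step 9
Reactants: 16 (2S,3R)-2-(4-hydroxy-3,5-dimethoxyphenyl)-3-(hydroxymethyl)-7-methoxy-2,3-dihydro-1-benzofuran-5-carbaldehyde, 17 malonic acid
Product: 19 (E)-3-[(2S,3R)-2-(4-hydroxy-3,5-dimethoxyphenyl)-3-(hydroxymethyl)-7-methoxy-2,3-dihydro-1-benzofuran-5-yl]prop-2-enoic acid, via arylidenemalonic acid 18 (not isolated)
Conditions: pyridine, piperidine (cat.), 80 °C; aq. HCl work-up
Reagents that add atoms: none
Why: Knoevenagel–Doebner condensation of the aldehyde with malonic acid followed by decarboxylation of 18 in hot pyridine should give the E acid (thermodynamic geometry), the free phenol and primary alcohol being tolerated and neither stereocentre being acidic, since C3 is not conjugated with the formyl group.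

Compound list
1 | 5-iodovanillin (4-hydroxy-3-iodo-5-methoxybenzaldehyde) | COc1cc(C=O)cc(I)c1O | starting material
2 | 3-iodo-5-methoxy-4-(methoxymethoxy)benzaldehyde | COCOc1c(I)cc(C=O)cc1OC | intermediate
3 | 2-[3-iodo-5-methoxy-4-(methoxymethoxy)phenyl]-1,3-dioxolane | COCOc1c(I)cc(C2OCCO2)cc1OC | intermediate
4 | 4-bromo-2,6-dimethoxyphenol | COc1cc(Br)cc(OC)c1O | starting material
5 | 5-bromo-1,3-dimethoxy-2-(methoxymethoxy)benzene | COCOc1c(OC)cc(Br)cc1OC | intermediate
6 | acenaphthylene-1,2-dione (acenaphthoquinone) | O=C1C(=O)c2cccc3cccc1c23 | starting material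
7 | cis-1,2-dimethyl-1,2-dihydroacenaphthylene-1,2-diol (meso; 1R,2S) | C[C@]1(O)[C@@](C)(O)c2cccc3cccc1c23 | intermediate
8 | tert-butyldimethyl(prop-2-yn-1-yloxy)silane | C#CCO[Si](C)(C)C(C)(C)C | starting material
9 | 2-[(E)-3-(tert-butyldimethylsilyloxy)prop-1-en-1-yl]-1,3,2-benzodioxaborole (formed in the flask) | CC(C)(C)[Si](C)(C)OC/C=C/B1Oc2ccccc2O1 | intermediate
10 | (E)-3-(tert-butyldimethylsilyloxy)prop-1-en-1-ylboronic acid cis-1,2-dimethylacenaphthylene-1,2-diyl ester | C[C@@]14OB(/C=C/CO[Si](C)(C)C(C)(C)C)O[C@@]4(C)c2cccc3cccc1c23 | intermediate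
11 | [3,5-dimethoxy-4-(methoxymethoxy)phenyl]lithium (formed in the flask) | [Li]c1cc(OC)c(OCOC)c(OC)c1 | intermediate
12 | lithium aryl(alkenyl)boronate complex of 11 and 10 (formed in the flask; configuration at boron not defined) | [Li+].COCOc1c(OC)cc(cc1OC)[B-]2(/C=C/CO[Si](C)(C)C(C)(C)C)O[C@@]3(C)c4cccc5cccc(c45)[C@@]3(C)O2 | intermediate
13 | (1S,2R)-3-(tert-butyldimethylsilyloxy)-1-[3,5-dimethoxy-4-(methoxymethoxy)phenyl]-2-[5-(1,3-dioxolan-2-yl)-3-methoxy-2-(methoxymethoxy)phenyl]propylboronic acid cis-1,2-dimethylacenaphthylene-1,2-diyl ester | COc1cc([C@@H](B2O[C@@]3(C)c4cccc5cccc(c45)[C@@]3(C)O2)[C@@H](CO[Si](C)(C)C(C)(C)C)c2cc(C3OCCO3)cc(OC)c2OCOC)cc(OC)c1OCOC | intermediate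
14 | (1S,2R)-3-(tert-butyldimethylsilyloxy)-1-[3,5-dimethoxy-4-(methoxymethoxy)phenyl]-2-[5-(1,3-dioxolan-2-yl)-3-methoxy-2-(methoxymethoxy)phenyl]propan-1-ol | COc1cc([C@@H](O)[C@@H](CO[Si](C)(C)C(C)(C)C)c2cc(C3OCCO3)cc(OC)c2OCOC)cc(OC)c1OCOC | intermediate
15 | 3-[(1S,2R)-1,3-dihydroxy-1-(4-hydroxy-3,5-dimethoxyphenyl)propan-2-yl]-4-hydroxy-5-methoxybenzaldehyde (formed in the flask) | COc1cc([C@@H](O)[C@@H](CO)c2cc(C=O)cc(OC)c2O)cc(OC)c1O | intermediate
16 | (2S,3R)-2-(4-hydroxy-3,5-dimethoxyphenyl)-3-(hydroxymethyl)-7-methoxy-2,3-dihydro-1-benzofuran-5-carbaldehyde | COc1cc([C@H]2Oc3c(OC)cc(C=O)cc3[C@@H]2CO)cc(OC)c1O | intermediate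
17 | malonic acid | O=C(O)CC(=O)O | starting material
18 | 2-{[(2S,3R)-2-(4-hydroxy-3,5-dimethoxyphenyl)-3-(hydroxymethyl)-7-methoxy-2,3-dihydro-1-benzofuran-5-yl]methylidene}propanedioic acid (formed in the flask) | COc1cc([C@H]2Oc3c(OC)cc(C=C(C(=O)O)C(=O)O)cc3[C@@H]2CO)cc(OC)c1O | intermediate
19 | (E)-3-[(2S,3R)-2-(4-hydroxy-3,5-dimethoxyphenyl)-3-(hydroxymethyl)-7-methoxy-2,3-dihydro-1-benzofuran-5-yl]prop-2-enoic acid | COc1cc([C@H]2Oc3c(OC)cc(/C=C/C(=O)O)cc3[C@@H]2CO)cc(OC)c1O | target

Total step count: 9. Longest linear sequence: 6 steps (1 → 2 → 3 → 13 → 14 → 16 → 19; the boronate arm 6 → 7 → 10 → 13 → 14 → 16 → 19 is equally long).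

Steps most likely to fail

Step 6. The alkenyl group may transmetalate directly to palladium (Suzuki coupling) instead of undergoing the metallate shift. Residual halide may also inhibit the cationic catalyst, or the ortho-substituted iodide may erode facial selectivity. The fallback is an auxiliary-controlled aldol that sets out from 3 and 5 and comes back to the route at 16. Aryllithium 11, made from 5 as in step 6, is formylated with DMF to 3,5-dimethoxy-4-(methoxymethoxy)benzaldehyde F1. Iodide 3 is coupled with the Reformatsky reagent BrZnCH2CO2Et (Pd2(dba)3, XPhos, THF, 60 °C) to ethyl 2-[5-(1,3-dioxolan-2-yl)-3-methoxy-2-(methoxymethoxy)phenyl]acetate F2. LiOH in THF/H2O saponifies this to 2-[5-(1,3-dioxolan-2-yl)-3-methoxy-2-(methoxymethoxy)phenyl]acetic acid F3. Acylation of (S)-4-benzyl-1,3-oxazolidin-2-one (PivCl, Et3N, LiCl, THF) should then give (S)-4-benzyl-3-(arylacetyl)oxazolidin-2-one F4. An Evans syn aldol of F4 with F1 (Bu2BOTf, i-Pr2NEt, CH2Cl2, −78 → 0 °C) should give the (2S,3S) aldol adduct F5, the auxiliary fixing the carbon that bears ring A. LiBH4 (THF, MeOH, 0 °C) then removes the auxiliary and gives the (1S,2R)-1,3-diol F6, the silyl-free analogue of 14. Under the conditions of step 8, F6 should close to 16.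

Step 8. The benzylic cation may fragment with loss of the hydroxymethyl carbon as formaldehyde, or be diverted by solvent or liberated formaldehyde while four protecting groups are still being removed. The fallback unmasks before the oxygen is installed; it sets out from 13 and comes back at 16 by way of 15. Treatment of 13 with aq. HCl in MeOH at rt, where C2 carries boron and cannot ionise, should give (1S,2R)-2-(5-formyl-2-hydroxy-3-methoxyphenyl)-3-hydroxy-1-(4-hydroxy-3,5-dimethoxyphenyl)propylboronic acid cis-1,2-dimethylacenaphthylene-1,2-diyl ester F7. Anhydrous Me3NO in THF at 60 °C then oxidises C–B with retention to 15 without touching the aldehyde. A trace of pyridinium tosylate in CH2Cl2 at 0 °C should close 15 to 16, far milder than the one-pot cascade.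

Step 9. Hot amine base may open ring B through the para-quinone methide of ring C, with capture by piperidine, or decarboxylation may stall. The fallback replaces the condensation with an olefination; it sets out from 16 and comes back at 19. Wittig reaction of 16 with the stabilised ylide Ph3P=CHCO2Me (toluene, 40 °C) should give methyl (E)-3-[(2S,3R)-2-(4-hydroxy-3,5-dimethoxyphenyl)-3-(hydroxymethyl)-7-methoxy-2,3-dihydro-1-benzofuran-5-yl]prop-2-enoate F8. LiOH in THF/H2O at rt followed by acidification should then give 19.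

Further compounds
F1 | step 6 | 3,5-dimethoxy-4-(methoxymethoxy)benzaldehyde | COCOc1c(OC)cc(C=O)cc1OC
F2 | step 6 | ethyl 2-[5-(1,3-dioxolan-2-yl)-3-methoxy-2-(methoxymethoxy)phenyl]acetate | CCOC(=O)Cc1cc(C2OCCO2)cc(OC)c1OCOC
F3 | step 6 | 2-[5-(1,3-dioxolan-2-yl)-3-methoxy-2-(methoxymethoxy)phenyl]acetic acid | OC(=O)Cc1cc(C2OCCO2)cc(OC)c1OCOC
F4 | step 6 | (S)-4-benzyl-3-{2-[5-(1,3-dioxolan-2-yl)-3-methoxy-2-(methoxymethoxy)phenyl]acetyl}-1,3-oxazolidin-2-one | O=C(Cc1cc(C2OCCO2)cc(OC)c1OCOC)N1[C@@H](Cc2ccccc2)COC1=O
F5 | step 6 | (S)-4-benzyl-3-{(2S,3S)-3-[3,5-dimethoxy-4-(methoxymethoxy)phenyl]-2-[5-(1,3-dioxolan-2-yl)-3-methoxy-2-(methoxymethoxy)phenyl]-3-hydroxypropanoyl}-1,3-oxazolidin-2-one | O=C([C@@H](c1cc(C2OCCO2)cc(OC)c1OCOC)[C@H](O)c1cc(OC)c(OCOC)c(OC)c1)N1[C@@H](Cc2ccccc2)COC1=O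
F6 | step 6 | (1S,2R)-1-[3,5-dimethoxy-4-(methoxymethoxy)phenyl]-2-[5-(1,3-dioxolan-2-yl)-3-methoxy-2-(methoxymethoxy)phenyl]propane-1,3-diol | COc1cc([C@@H](O)[C@@H](CO)c2cc(C3OCCO3)cc(OC)c2OCOC)cc(OC)c1OCOC
F7 | step 8 | (1S,2R)-2-(5-formyl-2-hydroxy-3-methoxyphenyl)-3-hydroxy-1-(4-hydroxy-3,5-dimethoxyphenyl)propylboronic acid cis-1,2-dimethylacenaphthylene-1,2-diyl ester | COc1cc([C@@H](B2O[C@@]3(C)c4cccc5cccc(c45)[C@@]3(C)O2)[C@@H](CO)c2cc(C=O)cc(OC)c2O)cc(OC)c1O
F8 | step 9 | methyl (E)-3-[(2S,3R)-2-(4-hydroxy-3,5-dimethoxyphenyl)-3-(hydroxymethyl)-7-methoxy-2,3-dihydro-1-benzofuran-5-yl]prop-2-enoate | COc1cc([C@H]2Oc3c(OC)cc(/C=C/C(=O)OC)cc3[C@@H]2CO)cc(OC)c1O
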